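**Retrosynthetic overview**
- The target is the C2-symmetric malonate diester of (13E)-labd-13-ene-8α,15-diol. Both C14–C15 bonds are disconnected at once (two-directional sp2–sp3 cross-coupling), which gives two molecules of the (E)-alkenyl iodide 8 and the symmetric core bis[(tributylstannyl)methyl] malonate 11.
- Enabling feature: each C15 is an ester-oxygen-bearing methylene without β-hydrogen, sitting between a malonate carbonyl and C14 of an E-configured 2-methylalk-1-enyl terminus (C16–C13=C14). An acyloxymethylstannane can deliver it, its ester carbonyl oxygen coordinating tin in a five-membered chelate.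
- 8 comes from the terminal alkyne 5 by syn-methylalumination/iodinolysis, which installs C16 and sets C13=C14 as E. 5 comes from the methyl ketone 2, made from (−)-sclareol 1 by excision of C14/C15; the ketone methyl carbon becomes C14.
- No ring is formed: rings A and B (trans-decalin with C5, C8, C9, C10) are taken intact from sclareol. 11 comes from (tributylstannyl)methanol and malonyl dichloride.

Key step: step 6

Remark: the decalin configuration of the target (5S,8R,9R,10S) is that of (−)-sclareol; 1, 9 and 10 are taken as purchased.

**Step 1**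
Reactants: 1 (−)-sclareol
Product: 2 8α-hydroxy-14,15-dinorlabdan-13-one
Conditions: OsO4 (2 mol %), NaIO4 (4 equiv), 2,6-lutidine, dioxane/H2O 3:1, rt
Reagents that add atoms: none
Why: Lemieux–Johnson oxidation: dihydroxylation of the vinyl group and periodate cleavage of the resulting 13,14,15-triol should remove C14 and C15 and leave the C13 oxygen as the ketone, the tertiary C8 alcohol and the four ring stereocentres being inert.

**Step 2**
Reactants: 2 8α-hydroxy-14,15-dinorlabdan-13-one
Product: 3 8α-(trimethylsilyloxy)-14,15-dinorlabdan-13-one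
Conditions: N-(trimethylsilyl)imidazole (2 equiv), CH2Cl2, rt
Reagents that add atoms: N-(trimethylsilyl)imidazole, C[Si](C)(C)n1ccnc1
Why: O-silylation with a silyl imidazole should protect the hindered tertiary alcohol without enolising the ketone, so that the alkoxide can neither be phosphorylated nor close onto C13 in step 3.

**Step 3**
Reactants: 3 8α-(trimethylsilyloxy)-14,15-dinorlabdan-13-one
Product: 5 8α-(trimethylsilyloxy)-15,16-dinorlabd-13-yne, via kinetic enol diethyl phosphate 4 (not isolated)
Conditions: LiN(iPr)2 (1.1 equiv), THF, −78 °C; ClP(O)(OEt)2 (1.1 equiv), −78 °C to rt; then LiN(iPr)2 (2.3 equiv), THF, −78 °C to rt; aq. NH4Cl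
Reagents that add atoms: diethyl chlorophosphate, CCOP(=O)(Cl)OCC (its atoms are held in 4 and leave again on the way to 5)
Why: Kinetic deprotonation at the methyl group, O-phosphorylation and base-induced β-elimination of diethyl phosphate (enol phosphate route from a methyl ketone to a terminal alkyne) should give the alkyne, which is held as its lithium acetylide until the quench and so cannot isomerise.

**Step 4**
Reactants: 5 8α-(trimethylsilyloxy)-15,16-dinorlabd-13-yne
Product: 8 (13E)-14-iodo-15-norlabd-13-en-8α-ol, via (E)-alkenyldimethylalane 6 (not isolated), via silylated alkenyl iodide 7 (not isolated)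
Conditions: AlMe3 (3 equiv), Cp2ZrCl2 (0.25 equiv), CH2Cl2, 0 °C to rt; I2 (1.3 equiv), THF, −30 to 0 °C; then 1 M HCl, THF, rt
Reagents that add atoms: trimethylaluminium, C[Al](C)C; iodine, II
Why: Zirconocene-catalysed Negishi carboalumination adds methyl to the internal and aluminium to the terminal alkyne carbon on the same face, iodinolysis of the C–Al bond proceeds with retention so that C13=C14 is set E, and the dilute acid of the work-up should cleave the tertiary trimethylsilyl ether.

**Step 5**
Reactants: 9 (tributylstannyl)methanol (2.1 equiv); 10 malonyl dichloride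
Product: 11 bis[(tributylstannyl)methyl] malonate
Conditions: pyridine (2.5 equiv), CH2Cl2, 0 °C to rt
Reagents that add atoms: none
Why: Twofold acylation of the primary alcohol by the diacid chloride under pyridine should give the symmetric diester, the C–Sn bonds being inert to an acid chloride in the absence of a palladium catalyst.

**Step 6**
Reactants: 8 (13E)-14-iodo-15-norlabd-13-en-8α-ol (2.3 equiv); 11 bis[(tributylstannyl)methyl] malonate
Product: 13 bis[(13E)-8α-hydroxylabd-13-en-15-yl] malonate, via monocoupled stannylmethyl labdenyl malonate 12 (not isolated)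
Conditions: Pd2(dba)3 (5 mol %), AsPh3 (40 mol %), CuI (20 mol %), NMP, 50 °C, argon, dark
Reagents that add atoms: none
Why: Each cycle is a Migita–Kosugi–Stille coupling: zerovalent palladium inserts into the C14–I bond of 8, the acyloxymethyl group of 11 passes from tin by way of copper to divalent palladium, and reductive elimination forges the C14–C15 bond; the first cycle gives 12 and the second, at the other stannylmethyl terminus, joins the two large halves to 13. The closest known reaction type is the palladium-catalysed hydroxymethylation or acyloxyalkylation of alkenyl and aryl halides by α-oxygenated alkyltributylstannanes under copper co-catalysis. No ring is closed and no stereocentre is created; the E geometry of C13=C14 from step 4 is carried through because oxidative addition and reductive elimination both retain alkene configuration. The step needs transfer of the oxygenated CH2 group instead of butyl, which the α-oxygen and the five-membered coordination of the ester carbonyl oxygen to tin should secure, and the transferred group has no β-hydrogen, so β-hydride elimination cannot intervene. It also needs the allylic malonate product to outlast zerovalent palladium, which the slight excess of 8 (palladium rests as the alkenylpalladium iodide), the weakly donating AsPh3 ligand and the moderate temperature should secure. The conditions are neutral, so the acidic malonate CH2, the ester links and the free tertiary C8 alcohols stay untouched and the final step needs no protecting group.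

**Compound list**
1 | (−)-sclareol, (13R)-labd-14-ene-8α,13-diol | C=C[C@](C)(O)CC[C@@H]1[C@@]2(C)CCCC(C)(C)[C@@H]2CC[C@@]1(C)O | starting material
2 | 8α-hydroxy-14,15-dinorlabdan-13-one | CC(=O)CC[C@@H]1[C@@]2(C)CCCC(C)(C)[C@@H]2CC[C@@]1(C)O | intermediate
3 | 8α-(trimethylsilyloxy)-14,15-dinorlabdan-13-one | CC(=O)CC[C@@H]1[C@@]2(C)CCCC(C)(C)[C@@H]2CC[C@@]1(C)O[Si](C)(C)C | intermediate
4 | diethyl 8α-(trimethylsilyloxy)-14,15-dinorlabd-13(16)-en-13-yl phosphate (kinetic enol phosphate) | C=C(OP(=O)(OCC)OCC)CC[C@@H]1[C@@]2(C)CCCC(C)(C)[C@@H]2CC[C@@]1(C)O[Si](C)(C)C | intermediate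
5 | 8α-(trimethylsilyloxy)-15,16-dinorlabd-13-yne | C#CCC[C@@H]1[C@@]2(C)CCCC(C)(C)[C@@H]2CC[C@@]1(C)O[Si](C)(C)C | intermediate
6 | dimethyl[(13E)-8α-(trimethylsilyloxy)-15-norlabd-13-en-14-yl]alane | C/C(=C\[Al](C)C)CC[C@@H]1[C@@]2(C)CCCC(C)(C)[C@@H]2CC[C@@]1(C)O[Si](C)(C)C | intermediate
7 | (13E)-14-iodo-8α-(trimethylsilyloxy)-15-norlabd-13-ene | C/C(=C\I)CC[C@@H]1[C@@]2(C)CCCC(C)(C)[C@@H]2CC[C@@]1(C)O[Si](C)(C)C | intermediate
8 | (13E)-14-iodo-15-norlabd-13-en-8α-ol | C/C(=C\I)CC[C@@H]1[C@@]2(C)CCCC(C)(C)[C@@H]2CC[C@@]1(C)O | intermediate
9 | (tributylstannyl)methanol | CCCC[Sn](CCCC)(CCCC)CO | starting material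
10 | malonyl dichloride | O=C(Cl)CC(=O)Cl | starting material
11 | bis[(tributylstannyl)methyl] malonate | CCCC[Sn](CCCC)(CCCC)COC(=O)CC(=O)OC[Sn](CCCC)(CCCC)CCCC | intermediate
12 | (13E)-8α-hydroxylabd-13-en-15-yl (tributylstannyl)methyl malonate | C/C(=C\COC(=O)CC(=O)OC[Sn](CCCC)(CCCC)CCCC)CC[C@@H]1[C@@]2(C)CCCC(C)(C)[C@@H]2CC[C@@]1(C)O | intermediate
13 | bis[(13E)-8α-hydroxylabd-13-en-15-yl] malonate (CNP0254645.1) | C/C(=C\COC(=O)CC(=O)OC/C=C(\C)CC[C@@H]1[C@@]2(C)CCCC(C)(C)[C@@H]2CC[C@@]1(C)O)CC[C@@H]1[C@@]2(C)CCCC(C)(C)[C@@H]2CC[C@@]1(C)O | target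

**Totals**
Total step count: 6. Longest linear sequence: 5 steps (steps 1, 2, 3, 4, 6).

**Steps most likely to fail**

1. Step 6. The sp3 acyloxymethyl group may leave tin too slowly, so that butyl transfer and protodestannylation compete, and zerovalent palladium may ionise the allylic malonate (decarboxylative allyl transfer) once 8 is used up. Fallback, setting out from 8 and coming back at 13: deprotonation and iodine–lithium exchange (n-BuLi 1.05 equiv, then t-BuLi 2.1 equiv, Et2O, −78 °C) should give lithium (13E)-14-lithio-15-norlabd-13-en-8α-olate F1 with retention of geometry. Trapping with dry paraformaldehyde forms the C14–C15 bond and gives (13E)-labd-13-ene-8α,15-diol F2. Acylation of F2 (2.1 equiv) with 10 under pyridine in CH2Cl2 at 0 °C should esterify only the primary allylic hydroxyl, the tertiary C8 hydroxyl being too hindered, and give 13.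

2. Step 3. Enolisation may be incompletely regioselective (deprotonation at C12 instead of the methyl group), and the alkyne may isomerise to allene or internal alkyne under the strong base. Fallback, setting out from 2 and coming back at 5: haloform cleavage of the methyl ketone (NaOBr, dioxane/H2O, 0 °C) with lactonisation on acidic work-up should give 14,15,16-trinorlabdan-13,8α-olide F3. Reduction with iBu2AlH (CH2Cl2, −78 °C) gives 8α,13-epoxy-14,15,16-trinorlabdan-13-ol F4. Ohira–Bestmann homologation (dimethyl (1-diazo-2-oxopropyl)phosphonate, K2CO3, MeOH) of the lactol gives 15,16-dinorlabd-13-yn-8α-ol F5, where the alkyne position is fixed by the aldehyde carbon. Silylation as in step 2 then gives 5.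

3. Step 5. Malonyl dichloride may form ketene under base, leading to oligomerisation and incomplete second acylation. Fallback, setting out from 9 and coming back at 11: heating 9 with Meldrum's acid (toluene, 100 °C) should open the dioxanedione to 3-oxo-3-[(tributylstannyl)methoxy]propanoic acid F6. Steglich esterification of F6 with a second equivalent of 9 (DCC, DMAP cat., CH2Cl2, 0 °C to rt) gives 11.

**Further compounds**
F1 | step 6 | lithium (13E)-14-lithio-15-norlabd-13-en-8α-olate | C/C(=C\[Li])CC[C@@H]1[C@@]2(C)CCCC(C)(C)[C@@H]2CC[C@@]1(C)O[Li]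
F2 | step 6 | (13E)-labd-13-ene-8α,15-diol | C/C(=C\CO)CC[C@@H]1[C@@]2(C)CCCC(C)(C)[C@@H]2CC[C@@]1(C)O
F3 | step 3 | 14,15,16-trinorlabdan-13,8α-olide | O=C3CC[C@@H]1[C@@]2(C)CCCC(C)(C)[C@@H]2CC[C@@]1(C)O3
F4 | step 3 | 8α,13-epoxy-14,15,16-trinorlabdan-13-ol (lactol, anomeric mixture) | OC3CC[C@@H]1[C@@]2(C)CCCC(C)(C)[C@@H]2CC[C@@]1(C)O3
F5 | step 3 | 15,16-dinorlabd-13-yn-8α-ol | C#CCC[C@@H]1[C@@]2(C)CCCC(C)(C)[C@@H]2CC[C@@]1(C)O
F6 | step 5 | 3-oxo-3-[(tributylstannyl)methoxy]propanoic acid | CCCC[Sn](CCCC)(CCCC)COC(=O)CC(=O)O
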